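These flasks move slowly: theta, at 0.29 M, reads 9.7% of complex with two exchanged after 120 min.

| flask | starting complex | incoming ligand | leaving ligand | remark | time |
|---|---|---|---|---|---|
| beta | 0.045 M | 1 equiv | 2 equiv | run made earlier |  |
| alpha | 0.11 M | 1 equiv | 2 equiv | run made earlier |  |
| theta | 0.29 M | 1 equiv | 2 equiv | run made earlier |  |
| grey | 0.040 M | 1.00 equiv | 2.00 equiv |  | 2.5 h |
| blue | 0.080 M | 1.00 equiv | 2.00 equiv |  | 2.5 h |
| violet | 0.15 M | 1.00 equiv | 2.00 equiv |  | 2.5 h |
| amber | 0.30 M | 1.00 equiv | 2.00 equiv |  | 2.5 h |

| run | time / min | complex with two exchanged / % | complex with three exchanged / % |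
|---|---|---|---|
| beta | 12.0 | 0 | 2.3 |
| beta | 40.0 | 0.7 | 0.9 |
| beta | 60.0 | 1.7 | 0 |
| beta | 120 | 4.7 | 0 |
| alpha | 25.0 | 1.7 | 0.1 |
| alpha | 50.0 | 4.5 | 1.3 |
| alpha | 80.0 | 4.7 | 0 |
| alpha | 120 | 5.9 | 1.6 |
| theta | 8.00 | 2.6 | 0 |
| theta | 20.0 | 5.6 | 0.2 |
| theta | 50.0 | 9.6 | 0 |
| theta | 120 | 9.7 | 1.6 |

(each reading ± 1 percentage point)

- a reading or a percentage of complex with two exchanged counts all its forms, free or not
- "hardly changes" means that all values lie within two and a half points (for a concentration: within two and a half percent of the largest)

- share of complex with two exchanged in all that became complex with two exchanged or complex with three exchanged or over-reaction product for grey, blue, violet, amber, in this order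
- the shape of the row from first to last (rises, then falls / falls, then rises / hardly changes / falls all the way / rises all the way)

The bench rule for a slow reaction between two partners charged in a set ratio is to read progress against the dose, concentration times time. It holds early on: beta at 120 min and alpha at 50.0 min have doses in the ratio 0.982, and they read 4.7% and 4.5%. Further on it breaks. Alpha at 120 min and theta at 50.0 min have doses in the ratio 0.910, yet theta reads 1.63 times what alpha reads, 9.6% against 5.9%, with a scatter of 1 percentage point. So past that border the dose doesn't tell us how much complex with two exchanged stands in the flask.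

The share asked for, the selectivity for complex with two exchanged, can still be reckoned from both ends. At zero dose we set the share at 100 percent, on our assumption that complex with three exchanged and over-reaction product form from complex with two exchanged. At the far end we take theta's last readings, and the complex with three exchanged read per complex with two exchanged there is our leak ratio, 0.165. It is a rough reading, 1.6% with the same scatter, and over-reaction product was never read, so we count it as nil. To join the ends we let the leak grow in proportion to dose; this is a guess of ours, and dose has just failed for the amount of complex with two exchanged. Amber's dose is 1.29 times theta's last, so it lies beyond the readings. Our row is 97.2%, 94.6%, 90.4% and 82.4%.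

The forecast gives 78%, 60%, 42% and 25%, also falls all the way but lower than ours at each of these points: “The share falls steadily.”

The flasks give 95.1%, 92.5%, 90.4% and 89.4%: falls all the way.

    starting complex + incoming ligand ⇌ leaving ligand + complex with one exchanged (K = 0.210, k = 2.50 M⁻¹ h⁻¹)
    complex with two exchanged + incoming ligand ⇌ leaving ligand + complex with three exchanged (K = 3.50, k = 1.50 M⁻¹ h⁻¹)
    starting complex + complex with two exchanged ⇌ idle adduct, settled at all times (K = 26.0 M⁻¹)
    complex with two exchanged + incoming ligand → over-reaction product (k = 0.580 M⁻¹ h⁻¹)
    complex with one exchanged + incoming ligand ⇌ leaving ligand + complex with two exchanged (K = 0.740, k = 20.0 M⁻¹ h⁻¹)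

In grey at the asked time, the half-life of free complex with two exchanged by the forward rate of its step to complex with three exchanged, taken alone, is 13 h, long against the 2.5 h. The relaxation half-life of that step alone in grey, both ways together, is 7.73 h, longer than the 0.568 h of the first exchange alone. For amber, the leak ratio scaled by dose gave 0.213, while the flask at 2.50 h holds 0.691% of complex with three exchanged and 0.361% of over-reaction product beside 8.88% of complex with two exchanged, idle adduct counted in, a ratio of 0.118.

The runs are simulated for an exercise; the scatter is artificial.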